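**Retrosynthetic overview**
1. Last ring: the acid-labile spiro-dihydrofuran is closed by Mo(CO)6/Et3N cycloisomerization of the 16-hydroxy-14-yne 29, under basic conditions only.
2. Spiro-tetrahydrofuran with C8 and C9: 7β-OH-directed β-epoxidation of the Δ8 bond, then invertive 5-exo opening at C9 by the C13 tertiary alcohol (8β-O and 9α-O set together).
3. Side chain and C13: allyl sulfone 13 opens the Sharpless-derived alkynyl epoxide 18 at its CH2 (C11–C12 bond; C13 by reagent control).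
4. Ring B and C10: Diels–Alder of the ring A vinylcyclohexene 7 with methyl but-2-ynoate (delivers Δ8, C17 and C11), then α-face hydrogenation (C5); C4 by asymmetric phase-transfer methylation.
5. Ring order: ring A (from 1), ring B (Diels–Alder), tetrahydrofuran (epoxide opening), dihydrofuran (cycloisomerization).

Assumption: compounds 20–30 carry labdane numbering (C17 = methyl on C8, C18 = α-methyl and C19 = β-CH2O on C4, C20 = methyl on C10, C16 = CH2O on C13; 5α-H and 10β-methyl implied by the parent name), and in step 1 the antipode of the commercial phase-transfer catalyst is used that gives (S)-2.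

**Route**

Step 1
Reactants: 1 tert-butyl 2-oxocyclohexane-1-carboxylate
Product: 2 tert-butyl (1S)-1-methyl-2-oxocyclohexane-1-carboxylate
Conditions: MeI, CsOH·H2O, Maruoka N-spiro binaphthyl quaternary ammonium bromide (1 mol %), toluene, −40 °C
Reagents that add atoms: iodomethane CI
Why: Asymmetric phase-transfer alkylation of a β-keto ester, in which the chiral ammonium enolate ion pair exposes one enolate face to MeI and so sets the C4 quaternary centre (S).

Step 2
Reactants: 2 tert-butyl (1S)-1-methyl-2-oxocyclohexane-1-carboxylate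
Product: 4 tert-butyl (1S)-1,3-dimethyl-2-oxocyclohexane-1-carboxylate as a mixture of C3 epimers, via lithium enolate 3 (not isolated)
Conditions: LiN(iPr)2, THF, −78 °C; then MeI, −78 to 0 °C
Reagents that add atoms: lithium diisopropylamide [Li+].CC(C)[N-]C(C)C (Li of 3); iodomethane CI
Why: Regiospecific enolate alkylation (C1 is quaternary, so only C3 can enolize); the new centre becomes sp2 in step 3, so its configuration does not matter.

Step 3
Reactants: 4 tert-butyl (1S)-1,3-dimethyl-2-oxocyclohexane-1-carboxylate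
Product: 6 tert-butyl (1S)-1,3-dimethyl-2-{[(trifluoromethyl)sulfonyl]oxy}cyclohex-2-ene-1-carboxylate, via potassium enolate 5 (not isolated)
Conditions: KN(SiMe3)2, THF, −78 °C; then PhNTf2, −78 °C to rt
Reagents that add atoms: potassium bis(trimethylsilyl)amide [K+].C[Si](C)(C)[N-][Si](C)(C)C (K of 5); N-phenylbis(trifluoromethanesulfonimide) O=S(=O)(N(c1ccccc1)S(=O)(=O)C(F)(F)F)C(F)(F)F
Why: Enol triflate formation from the only possible (tetrasubstituted) enolate; the quaternary centre is untouched.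

Step 4
Reactants: 6 tert-butyl (1S)-1,3-dimethyl-2-{[(trifluoromethyl)sulfonyl]oxy}cyclohex-2-ene-1-carboxylate
Product: 7 tert-butyl (1S)-2-ethenyl-1,3-dimethylcyclohex-2-ene-1-carboxylate
Conditions: Bu3SnCH=CH2, Pd(PPh3)4 (5 mol %), LiCl, THF, 65 °C
Reagents that add atoms: tributyl(vinyl)stannane C=C[Sn](CCCC)(CCCC)CCCC
Why: Stille cross-coupling of a hindered enol triflate (LiCl assists transmetalation) gives the 1-vinylcyclohexene diene.

Step 5
Reactants: 7 tert-butyl (1S)-2-ethenyl-1,3-dimethylcyclohex-2-ene-1-carboxylate, 8 methyl but-2-ynoate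
Product: 9 1-tert-butyl 5-methyl (1S,4aS)-1,4a,6-trimethyl-1,2,3,4,4a,7-hexahydronaphthalene-1,5-dicarboxylate
Conditions: 8 (3 equiv), BHT (cat.), toluene, 140 °C, sealed tube
Reagents that add atoms: none
Why: Diels–Alder reaction that forms ring B: the unsubstituted vinyl terminus (largest HOMO coefficient, least hindered) bonds to the β-carbon of the ynoate, so C8 carries the methyl and C9 the ester, and the dienophile adds to the diene face opposite the pseudoaxial CO2tBu group on C4, so the C10 quaternary centre forms with its methyl cis to C19 (4aS).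

Step 6
Reactants: 9 1-tert-butyl 5-methyl (1S,4aS)-1,4a,6-trimethyl-1,2,3,4,4a,7-hexahydronaphthalene-1,5-dicarboxylate
Product: 10 1-tert-butyl 5-methyl (1S,4aS,8aR)-1,4a,6-trimethyl-1,2,3,4,4a,7,8,8a-octahydronaphthalene-1,5-dicarboxylate
Conditions: H2 (1 atm), Pd/C (10 wt %), EtOAc, rt
Reagents that add atoms: none
Why: Chemoselective heterogeneous hydrogenation of the isolated trisubstituted C5=C6 bond (the tetrasubstituted conjugated C8=C9 bond is inert) from the α face, opposite the two β-axial groups on C4 and C10, gives the trans ring fusion (5α-H) as with Δ5-steroids.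

Step 7
Reactants: 10 1-tert-butyl 5-methyl (1S,4aS,8aR)-1,4a,6-trimethyl-1,2,3,4,4a,7,8,8a-octahydronaphthalene-1,5-dicarboxylate
Product: 11 [(1S,4aS,8aR)-5-(hydroxymethyl)-1,4a,6-trimethyl-1,2,3,4,4a,7,8,8a-octahydronaphthalen-1-yl]methanol
Conditions: LiAlH4, THF, 0 °C to reflux; H2O quench
Reagents that add atoms: none
Why: Hydride reduction of both esters (1,2-reduction of the fully substituted enoate) gives the C11 allylic and the C19 neopentyl alcohol.

Step 8
Reactants: 11 [(1S,4aS,8aR)-5-(hydroxymethyl)-1,4a,6-trimethyl-1,2,3,4,4a,7,8,8a-octahydronaphthalen-1-yl]methanol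
Product: 13 [(1S,4aS,8aR)-1,4a,6-trimethyl-5-[(phenylsulfonyl)methyl]-1,2,3,4,4a,7,8,8a-octahydronaphthalen-1-yl]methanol, via allylic bromide 12 (not isolated)
Conditions: PBr3 (0.4 equiv), pyridine (cat.), Et2O, −20 °C; then PhSO2Na, DMF, rt
Reagents that add atoms: phosphorus tribromide BrP(Br)Br (Br of 12); sodium benzenesulfinate [Na+].[O-]S(=O)c1ccccc1
Why: The primary allylic alcohol is brominated much faster than the hindered neopentyl C19 alcohol, and SN2 displacement by the soft sulfur nucleophile of the sulfinate gives the allyl sulfone.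

Step 9
Reactants: 14 2-bromoprop-2-en-1-ol, 15 ethynyl(trimethyl)silane
Product: 16 2-methylidene-4-(trimethylsilyl)but-3-yn-1-ol
Conditions: PdCl2(PPh3)2 (2 mol %), CuI (4 mol %), iPr2NH, THF, rt
Reagents that add atoms: none
Why: Sonogashira coupling of the vinyl bromide with the terminal alkyne.

Step 10
Reactants: 16 2-methylidene-4-(trimethylsilyl)but-3-yn-1-ol
Product: 17 {(2R)-2-[(trimethylsilyl)ethynyl]oxiran-2-yl}methanol
Conditions: Ti(OiPr)4 (10 mol %), D-(−)-diethyl tartrate (12 mol %), tBuOOH, 4 Å molecular sieves, CH2Cl2, −20 °C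
Reagents that add atoms: tert-butyl hydroperoxide CC(C)(C)OO
Why: Sharpless asymmetric epoxidation of a 2-substituted allylic alcohol, in which D-(−)-tartrate delivers oxygen to the face that gives the (R)-epoxide (the same facial sense that turns 2-methylprop-2-en-1-ol into (R)-2-methylglycidol) and thereby fixes the future C13 configuration.

Step 11
Reactants: 17 {(2R)-2-[(trimethylsilyl)ethynyl]oxiran-2-yl}methanol
Product: 18 tert-butyl(dimethyl)({(2S)-2-[(trimethylsilyl)ethynyl]oxiran-2-yl}methoxy)silane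
Conditions: TBSCl, imidazole, CH2Cl2, 0 °C
Reagents that add atoms: tert-butyldimethylsilyl chloride CC(C)(C)[Si](C)(C)Cl
Why: Silylation under mild non-alkoxide conditions avoids the Payne rearrangement; the descriptor becomes S only through the change in CIP priorities.

Step 12
Reactants: 13 [(1S,4aS,8aR)-1,4a,6-trimethyl-5-[(phenylsulfonyl)methyl]-1,2,3,4,4a,7,8,8a-octahydronaphthalen-1-yl]methanol, 18 tert-butyl(dimethyl)({(2S)-2-[(trimethylsilyl)ethynyl]oxiran-2-yl}methoxy)silane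
Product: 20 (13R)-16-[(tert-butyldimethylsilyl)oxy]-11-(phenylsulfonyl)-15-(trimethylsilyl)labd-8-en-14-yne-13,19-diol as a mixture of C11 epimers, via dilithio sulfone 19 (not isolated)
Conditions: n-BuLi (2.1 equiv), THF–HMPA, −78 °C; then 18, −78 to 0 °C; H2O quench
Reagents that add atoms: n-butyllithium [Li]CCCC (Li of 19)
Why: The α-sulfonyl allyl carbanion reacts at the carbon next to sulfur and opens the 2,2-disubstituted epoxide at its CH2 terminus (SN2), which forms the C11–C12 bond and frees the C13 tertiary alcohol with the epoxide configuration retained (13R).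

Step 13
Reactants: 20 (13R)-16-[(tert-butyldimethylsilyl)oxy]-11-(phenylsulfonyl)-15-(trimethylsilyl)labd-8-en-14-yne-13,19-diol
Product: 21 (13R)-16-[(tert-butyldimethylsilyl)oxy]-15-(trimethylsilyl)labd-8-en-14-yne-13,19-diol
Conditions: Na(Hg) (6 % Na), Na2HPO4, MeOH–THF, −20 °C
Reagents that add atoms: none
Why: Reductive desulfonylation of the allyl sulfone, in which the allyl anion is protonated at the less substituted C11 terminus so that the tetrasubstituted Δ8 bond is kept.

Step 14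
Reactants: 21 (13R)-16-[(tert-butyldimethylsilyl)oxy]-15-(trimethylsilyl)labd-8-en-14-yne-13,19-diol
Product: 22 (13R)-16-[(tert-butyldimethylsilyl)oxy]-13-hydroxy-15-(trimethylsilyl)labd-8-en-14-yn-19-yl acetate
Conditions: Ac2O, pyridine, DMAP (cat.), CH2Cl2, 0 °C
Reagents that add atoms: acetic anhydride CC(=O)OC(C)=O
Why: Chemoselective acylation of the primary C19 alcohol; the tertiary propargylic C13 alcohol does not react under these conditions.

Step 15
Reactants: 22 (13R)-16-[(tert-butyldimethylsilyl)oxy]-13-hydroxy-15-(trimethylsilyl)labd-8-en-14-yn-19-yl acetate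
Product: 23 (13R)-16-[(tert-butyldimethylsilyl)oxy]-13-hydroxy-7-oxo-15-(trimethylsilyl)labd-8-en-14-yn-19-yl acetate
Conditions: Rh2(cap)4 (1 mol %; cap = caprolactamate, C6H10NO), tBuOOH (5 equiv), K2CO3, CH2Cl2, rt
Reagents that add atoms: tert-butyl hydroperoxide CC(C)(C)OO
Why: Radical allylic oxidation (tert-butylperoxyl chain) at the ring C7 methylene, whose axial C–H is aligned with the alkene π system and which is less hindered than the neopentyl-like C11 methylene, gives the tetrasubstituted enone.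

Step 16
Reactants: 23 (13R)-16-[(tert-butyldimethylsilyl)oxy]-13-hydroxy-7-oxo-15-(trimethylsilyl)labd-8-en-14-yn-19-yl acetate
Product: 24 (13R)-16-[(tert-butyldimethylsilyl)oxy]-7β,13-dihydroxy-15-(trimethylsilyl)labd-8-en-14-yn-19-yl acetate
Conditions: NaBH4, CeCl3·7H2O, MeOH, −78 to −20 °C
Reagents that add atoms: none
Why: Luche 1,2-reduction with axial hydride delivery from the α face gives the pseudoequatorial 7β-alcohol (7S).

Step 17
Reactants: 24 (13R)-16-[(tert-butyldimethylsilyl)oxy]-7β,13-dihydroxy-15-(trimethylsilyl)labd-8-en-14-yn-19-yl acetate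
Product: 26 (13R)-16-[(tert-butyldimethylsilyl)oxy]-9α,13-epoxy-7β,8β-dihydroxy-15-(trimethylsilyl)labd-14-yn-19-yl acetate, via 8β,9β-epoxide 25 (not isolated)
Conditions: mCPBA, CH2Cl2, 0 °C; then CSA (10 mol %), 0 °C to rt
Reagents that add atoms: 3-chloroperoxybenzoic acid OOC(=O)c1cccc(Cl)c1
Why: Henbest hydroxyl-directed epoxidation places the epoxide on the β face syn to the 7β-OH (as cholest-4-en-3β-ol gives the 4β,5β-epoxide), and acid-catalysed 5-exo-tet opening at C9 by the C13 hydroxyl with inversion (trans-diaxial, Fürst–Plattner) sets 9α-O and leaves 8β-OH, so the spiro tetrahydrofuran and both C8 and C9 are fixed in one operation.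

Step 18
Reactants: 26 (13R)-16-[(tert-butyldimethylsilyl)oxy]-9α,13-epoxy-7β,8β-dihydroxy-15-(trimethylsilyl)labd-14-yn-19-yl acetate
Product: 27 (13R)-16-[(tert-butyldimethylsilyl)oxy]-9α,13-epoxy-8β-hydroxy-7-oxo-15-(trimethylsilyl)labd-14-yn-19-yl acetate
Conditions: Dess–Martin periodinane, NaHCO3, CH2Cl2, 0 °C to rt
Reagents that add atoms: none
Why: Oxidation of the secondary C7 alcohol only; the tertiary C8 alcohol cannot be oxidized, and C8 carries no hydrogen, so it cannot epimerize.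

Step 19
Reactants: 27 (13R)-16-[(tert-butyldimethylsilyl)oxy]-9α,13-epoxy-8β-hydroxy-7-oxo-15-(trimethylsilyl)labd-14-yn-19-yl acetate
Product: 28 (13R)-16-[(tert-butyldimethylsilyl)oxy]-9α,13-epoxy-7-oxo-15-(trimethylsilyl)labd-14-yne-8β,19-diyl diacetate
Conditions: Ac2O, DMAP (2 equiv), Et3N, CH2Cl2, 40 °C
Reagents that add atoms: acetic anhydride CC(=O)OC(C)=O
Why: DMAP-catalysed acylation (N-acetylpyridinium transfer) of the hindered tertiary α-ketol.

Step 20
Reactants: 28 (13R)-16-[(tert-butyldimethylsilyl)oxy]-9α,13-epoxy-7-oxo-15-(trimethylsilyl)labd-14-yne-8β,19-diyl diacetate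
Product: 29 (13R)-9α,13-epoxy-16-hydroxy-7-oxolabd-14-yne-8β,19-diyl diacetate
Conditions: Bu4NF (2.5 equiv), AcOH (2.5 equiv), THF, 0 °C to rt
Reagents that add atoms: none
Why: Fluoride cleaves the O–Si bond of the silyl ether and the C(sp)–Si bond of the silylalkyne in one operation, and AcOH buffering protects the two acetates.

Step 21
Reactants: 29 (13R)-9α,13-epoxy-16-hydroxy-7-oxolabd-14-yne-8β,19-diyl diacetate
Product: 30 (13R)-9α,13:15,16-diepoxy-7-oxolabd-14-ene-8β,19-diyl diacetate (the target CNP0351241.1)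
Conditions: Mo(CO)6 (25 mol %), Et3N, Et2O, hν (350 nm), rt
Reagents that add atoms: none
Why: McDonald alkynol cycloisomerization, in which the terminal alkyne becomes a molybdenum vinylidene that the C16 hydroxyl attacks (5-endo) to give the 2,3-dihydrofuran under basic conditions that the acid-labile product tolerates; C13 is not touched.

**Compound list**

1 | tert-butyl 2-oxocyclohexane-1-carboxylate | O=C1CCCCC1C(=O)OC(C)(C)C | starting material
2 | tert-butyl (1S)-1-methyl-2-oxocyclohexane-1-carboxylate | C[C@]1(C(=O)OC(C)(C)C)CCCCC1=O | intermediate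
3 | lithium enolate of 2 (not isolated) | C[C@]1(C(=O)OC(C)(C)C)CCCC=C1O[Li] | intermediate
4 | tert-butyl (1S)-1,3-dimethyl-2-oxocyclohexane-1-carboxylate (C3 epimers) | C[C@]1(C(=O)OC(C)(C)C)CCCC(C)C1=O | intermediate
5 | potassium enolate of 4 (not isolated) | C[C@]1(C(=O)OC(C)(C)C)CCCC(C)=C1O[K] | intermediate
6 | tert-butyl (1S)-1,3-dimethyl-2-{[(trifluoromethyl)sulfonyl]oxy}cyclohex-2-ene-1-carboxylate | C[C@]1(C(=O)OC(C)(C)C)CCCC(C)=C1OS(=O)(=O)C(F)(F)F | intermediate
7 | tert-butyl (1S)-2-ethenyl-1,3-dimethylcyclohex-2-ene-1-carboxylate | C[C@]1(C(=O)OC(C)(C)C)CCCC(C)=C1C=C | intermediate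
8 | methyl but-2-ynoate | CC#CC(=O)OC | starting material
9 | 1-tert-butyl 5-methyl (1S,4aS)-1,4a,6-trimethyl-1,2,3,4,4a,7-hexahydronaphthalene-1,5-dicarboxylate | C[C@]1(C(=O)OC(C)(C)C)CCC[C@@]2(C)C1=CCC(C)=C2C(=O)OC | intermediate
10 | 1-tert-butyl 5-methyl (1S,4aS,8aR)-1,4a,6-trimethyl-1,2,3,4,4a,7,8,8a-octahydronaphthalene-1,5-dicarboxylate | C[C@]1(C(=O)OC(C)(C)C)CCC[C@@]2(C)[C@H]1CCC(C)=C2C(=O)OC | intermediate
11 | [(1S,4aS,8aR)-5-(hydroxymethyl)-1,4a,6-trimethyl-1,2,3,4,4a,7,8,8a-octahydronaphthalen-1-yl]methanol | C[C@]1(CO)CCC[C@@]2(C)[C@H]1CCC(C)=C2CO | intermediate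
12 | [(1S,4aS,8aR)-5-(bromomethyl)-1,4a,6-trimethyl-1,2,3,4,4a,7,8,8a-octahydronaphthalen-1-yl]methanol (not isolated) | C[C@]1(CO)CCC[C@@]2(C)[C@H]1CCC(C)=C2CBr | intermediate
13 | [(1S,4aS,8aR)-1,4a,6-trimethyl-5-[(phenylsulfonyl)methyl]-1,2,3,4,4a,7,8,8a-octahydronaphthalen-1-yl]methanol | C[C@]1(CO)CCC[C@@]2(C)[C@H]1CCC(C)=C2CS(=O)(=O)c1ccccc1 | intermediate
14 | 2-bromoprop-2-en-1-ol | OCC(Br)=C | starting material
15 | ethynyl(trimethyl)silane | C#C[Si](C)(C)C | starting material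
16 | 2-methylidene-4-(trimethylsilyl)but-3-yn-1-ol | OCC(=C)C#C[Si](C)(C)C | intermediate
17 | {(2R)-2-[(trimethylsilyl)ethynyl]oxiran-2-yl}methanol | OC[C@]1(C#C[Si](C)(C)C)CO1 | intermediate
18 | tert-butyl(dimethyl)({(2S)-2-[(trimethylsilyl)ethynyl]oxiran-2-yl}methoxy)silane | CC(C)(C)[Si](C)(C)OC[C@]1(C#C[Si](C)(C)C)CO1 | intermediate
19 | C11,O19-dilithio derivative of 13 (not isolated) | C[C@]1(CO[Li])CCC[C@@]2(C)[C@H]1CCC(C)=C2C([Li])S(=O)(=O)c1ccccc1 | intermediate
20 | (13R)-16-[(tert-butyldimethylsilyl)oxy]-11-(phenylsulfonyl)-15-(trimethylsilyl)labd-8-en-14-yne-13,19-diol (C11 epimers) | C[C@]1(CO)CCC[C@@]2(C)[C@H]1CCC(C)=C2C(S(=O)(=O)c1ccccc1)C[C@](O)(CO[Si](C)(C)C(C)(C)C)C#C[Si](C)(C)C | intermediate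
21 | (13R)-16-[(tert-butyldimethylsilyl)oxy]-15-(trimethylsilyl)labd-8-en-14-yne-13,19-diol | C[C@]1(CO)CCC[C@@]2(C)[C@H]1CCC(C)=C2CC[C@](O)(CO[Si](C)(C)C(C)(C)C)C#C[Si](C)(C)C | intermediate
22 | (13R)-16-[(tert-butyldimethylsilyl)oxy]-13-hydroxy-15-(trimethylsilyl)labd-8-en-14-yn-19-yl acetate | CC(=O)OC[C@@]1(C)CCC[C@@]2(C)[C@H]1CCC(C)=C2CC[C@](O)(CO[Si](C)(C)C(C)(C)C)C#C[Si](C)(C)C | intermediate
23 | (13R)-16-[(tert-butyldimethylsilyl)oxy]-13-hydroxy-7-oxo-15-(trimethylsilyl)labd-8-en-14-yn-19-yl acetate | CC(=O)OC[C@@]1(C)CCC[C@@]2(C)[C@H]1CC(=O)C(C)=C2CC[C@](O)(CO[Si](C)(C)C(C)(C)C)C#C[Si](C)(C)C | intermediate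
24 | (13R)-16-[(tert-butyldimethylsilyl)oxy]-7β,13-dihydroxy-15-(trimethylsilyl)labd-8-en-14-yn-19-yl acetate | CC(=O)OC[C@@]1(C)CCC[C@@]2(C)[C@H]1C[C@H](O)C(C)=C2CC[C@](O)(CO[Si](C)(C)C(C)(C)C)C#C[Si](C)(C)C | intermediate
25 | (13R)-16-[(tert-butyldimethylsilyl)oxy]-8β,9β-epoxy-7β,13-dihydroxy-15-(trimethylsilyl)labd-14-yn-19-yl acetate (not isolated) | CC(=O)OC[C@@]1(C)CCC[C@@]2(C)[C@H]1C[C@H](O)[C@]3(C)O[C@]23CC[C@](O)(CO[Si](C)(C)C(C)(C)C)C#C[Si](C)(C)C | intermediate
26 | (13R)-16-[(tert-butyldimethylsilyl)oxy]-9α,13-epoxy-7β,8β-dihydroxy-15-(trimethylsilyl)labd-14-yn-19-yl acetate | CC(=O)OC[C@@]1(C)CCC[C@@]2(C)[C@H]1C[C@H](O)[C@](C)(O)[C@]21CC[C@](CO[Si](C)(C)C(C)(C)C)(C#C[Si](C)(C)C)O1 | intermediate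
27 | (13R)-16-[(tert-butyldimethylsilyl)oxy]-9α,13-epoxy-8β-hydroxy-7-oxo-15-(trimethylsilyl)labd-14-yn-19-yl acetate | CC(=O)OC[C@@]1(C)CCC[C@@]2(C)[C@H]1CC(=O)[C@](C)(O)[C@]21CC[C@](CO[Si](C)(C)C(C)(C)C)(C#C[Si](C)(C)C)O1 | intermediate
28 | (13R)-16-[(tert-butyldimethylsilyl)oxy]-9α,13-epoxy-7-oxo-15-(trimethylsilyl)labd-14-yne-8β,19-diyl diacetate | CC(=O)OC[C@@]1(C)CCC[C@@]2(C)[C@H]1CC(=O)[C@](C)(OC(C)=O)[C@]21CC[C@](CO[Si](C)(C)C(C)(C)C)(C#C[Si](C)(C)C)O1 | intermediate
29 | (13R)-9α,13-epoxy-16-hydroxy-7-oxolabd-14-yne-8β,19-diyl diacetate | CC(=O)OC[C@@]1(C)CCC[C@@]2(C)[C@H]1CC(=O)[C@](C)(OC(C)=O)[C@]21CC[C@](CO)(C#C)O1 | intermediate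
30 | (13R)-9α,13:15,16-diepoxy-7-oxolabd-14-ene-8β,19-diyl diacetate (CNP0351241.1) | CC(=O)OC[C@@]1(C)CCC[C@@]2(C)[C@H]1CC(=O)[C@](C)(OC(C)=O)[C@]21CC[C@]2(C=COC2)O1 | target

**Step count**

Total step count: 21.
Longest linear sequence: 18 steps (steps 1–8, then 12–21); epoxide 18 is made in 3 steps (9–11).

**Three steps most likely to fail**

Step 5 (Diels–Alder). The hindered diene may react slowly with the ynoate, and the face selectivity exerted by the C4 ester may be modest. The fallback sets out from 7 and comes back to the route at 11. It replaces the thermally driven ynoate by a Lewis-acid-activated ynal, which reacts at low temperature and should sharpen regio- and face selectivity. Diene 7 and but-2-ynal are combined with Me2AlCl in CH2Cl2 at −78 °C to give tert-butyl (1S,4aS)-5-formyl-1,4a,6-trimethyl-1,2,3,4,4a,7-hexahydronaphthalene-1-carboxylate F1. Hydrogenation over Pd/C in EtOAc gives tert-butyl (1S,4aS,8aR)-5-formyl-1,4a,6-trimethyl-1,2,3,4,4a,7,8,8a-octahydronaphthalene-1-carboxylate F2. LiAlH4 in THF then reduces the aldehyde and the ester together to diol 11.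

Step 15 (allylic oxidation). C11 or C17 may be oxidized in competition with C7. The fallback sets out from 20 and comes back at 23; it keeps the sulfone as a blocking group for C11 and moves the oxidation ahead of the desulfonylation. Compound 20 is acetylated at C19 (Ac2O, pyridine) to (13R)-16-[(tert-butyldimethylsilyl)oxy]-13-hydroxy-11-(phenylsulfonyl)-15-(trimethylsilyl)labd-8-en-14-yn-19-yl acetate F3. Oxidation with Rh2(cap)4 and tBuOOH, where the C11–H next to the sulfone is deactivated, gives (13R)-16-[(tert-butyldimethylsilyl)oxy]-13-hydroxy-7-oxo-11-(phenylsulfonyl)-15-(trimethylsilyl)labd-8-en-14-yn-19-yl acetate F4. The vinylogous β-keto sulfone is then cleaved with Al(Hg) in aqueous THF, and DBU brings the double bond back into conjugation to give 23.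

Step 17 (directed epoxidation and spirocyclization). The epoxide may form on the α face, or the developing C9 cation may rearrange (C10 methyl shift) before the C13 hydroxyl closes the ring. The fallback sets out from 23 and comes back at 27; it builds the C9–O bond by conjugate addition and the C8–O bond by enolate oxidation. KN(SiMe3)2 and then Me3SiCl in THF at −78 °C convert 23, by intramolecular oxa-Michael addition of the C13 alkoxide to C9 (axial attack from the α face) and O-silylation of the enolate, into (13R)-16-[(tert-butyldimethylsilyl)oxy]-9α,13-epoxy-15-(trimethylsilyl)-7-[(trimethylsilyl)oxy]labd-7-en-14-yn-19-yl acetate F5. Rubottom oxidation with dimethyldioxirane in acetone at −78 °C, attacking C8 anti to the axial C9–O bond (β face), gives after silyl migration (13R)-16-[(tert-butyldimethylsilyl)oxy]-9α,13-epoxy-7-oxo-15-(trimethylsilyl)-8β-[(trimethylsilyl)oxy]labd-14-yn-19-yl acetate F6. AcOH–H2O–THF removes the Me3Si group and gives 27.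

**Further compounds**

F1 | step 5 | tert-butyl (1S,4aS)-5-formyl-1,4a,6-trimethyl-1,2,3,4,4a,7-hexahydronaphthalene-1-carboxylate | C[C@]1(C(=O)OC(C)(C)C)CCC[C@@]2(C)C1=CCC(C)=C2C=O
F2 | step 5 | tert-butyl (1S,4aS,8aR)-5-formyl-1,4a,6-trimethyl-1,2,3,4,4a,7,8,8a-octahydronaphthalene-1-carboxylate | C[C@]1(C(=O)OC(C)(C)C)CCC[C@@]2(C)[C@H]1CCC(C)=C2C=O
F3 | step 15 | (13R)-16-[(tert-butyldimethylsilyl)oxy]-13-hydroxy-11-(phenylsulfonyl)-15-(trimethylsilyl)labd-8-en-14-yn-19-yl acetate | CC(=O)OC[C@@]1(C)CCC[C@@]2(C)[C@H]1CCC(C)=C2C(S(=O)(=O)c1ccccc1)C[C@](O)(CO[Si](C)(C)C(C)(C)C)C#C[Si](C)(C)C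
F4 | step 15 | (13R)-16-[(tert-butyldimethylsilyl)oxy]-13-hydroxy-7-oxo-11-(phenylsulfonyl)-15-(trimethylsilyl)labd-8-en-14-yn-19-yl acetate | CC(=O)OC[C@@]1(C)CCC[C@@]2(C)[C@H]1CC(=O)C(C)=C2C(S(=O)(=O)c1ccccc1)C[C@](O)(CO[Si](C)(C)C(C)(C)C)C#C[Si](C)(C)C
F5 | step 17 | (13R)-16-[(tert-butyldimethylsilyl)oxy]-9α,13-epoxy-15-(trimethylsilyl)-7-[(trimethylsilyl)oxy]labd-7-en-14-yn-19-yl acetate | CC(=O)OC[C@@]1(C)CCC[C@@]2(C)[C@H]1CC(O[Si](C)(C)C)=C(C)[C@]21CC[C@](CO[Si](C)(C)C(C)(C)C)(C#C[Si](C)(C)C)O1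
F6 | step 17 | (13R)-16-[(tert-butyldimethylsilyl)oxy]-9α,13-epoxy-7-oxo-15-(trimethylsilyl)-8β-[(trimethylsilyl)oxy]labd-14-yn-19-yl acetate | CC(=O)OC[C@@]1(C)CCC[C@@]2(C)[C@H]1CC(=O)[C@](C)(O[Si](C)(C)C)[C@]21CC[C@](CO[Si](C)(C)C(C)(C)C)(C#C[Si](C)(C)C)O1
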